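Numbering (eudesmane): ring A = C1-C2-C3-C4-C5-C10, ring B = C5-C6-C7-C8-C9-C10, C14 on C10, C15 on C4, C11(=C13)-C12 on C7; β is the face of C14.
Cuts, in retrosynthetic order: C5–OOH (ene reaction, back to a C4=C5 alkene with C15 as methyl), the C3 and C8 acyl groups, C3–O (allylic oxidation), C11=C13 and C7–C11 (methylenation, enolate allylation), C4–C15 (methyl addition to a ketone), and last C6–C7 together with C5–C10.
Enabling feature: C4 is sp2 and lies next to C5, and C8 carries oxygen. Read as a C4 ketone and a C8 enol silane, ring B is the cyclohexene of a Diels–Alder reaction between the C5=C6 vinyl ketone and the C7=C8–C9=C10 2-silyloxydiene. Electrophilic C6 lies opposite nucleophilic C7, C5 opposite the methyl-bearing C10, and C1–C4 form the bridge that becomes ring A.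
Forward: the chain is joined from hex-5-yn-1-ol (C9, C10, C1–C4) by carboalumination (C14), Stille coupling (C8, C7) and vinyl Grignard addition (C5, C6). Rings A and B close together in step 7, followed by C15 and the C4=C5 alkene, the C7/C8 side of ring B, the C3 oxygen, and the hydroperoxide last.
Stereochemistry: C10 comes from the chiral boron Lewis acid (enone face combined with endo mode). C7 is set by equilibration to the equatorial position of a ring B chair locked by axial C14, C8 and C3 by hydride delivery from the α face, and C5 by attack of singlet oxygen anti to C14.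

Key step: step 7

Assumption: the catalyst is of the appropriate handedness to leave the Re face of C5 open; correlation of 19 settles the choice.

Step 1
Reactants: 1 hex-5-yn-1-ol; 2 trimethylaluminium
Product: 4 (E)-6-iodo-5-methylhex-5-en-1-ol, via alkenylalane 3 (not isolated)
Conditions: Me3Al (3 equiv), Cp2ZrCl2 (0.25 equiv), CH2Cl2, 0 °C to rt; then I2, THF, −30 to 0 °C; aq. potassium sodium tartrate
Reagents that add atoms: trimethylaluminium C[Al](C)C; iodine [I][I]
Why: Negishi zirconium-catalysed carboalumination adds methyl and aluminium syn across the terminal alkyne with methyl on the internal carbon (the hydroxyl travels as its aluminium alkoxide), and iodinolysis of the C–Al bond with retention should give only the E iodide that later places C1 outside and C14 inside on the diene.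

Step 2
Reactants: 4 (E)-6-iodo-5-methylhex-5-en-1-ol
Product: 5 (E)-6-iodo-5-methylhex-5-enoic acid
Conditions: 2,2,6,6-tetramethylpiperidin-1-oxyl (0.2 equiv), PhI(OAc)2 (2.2 equiv), MeCN/H2O 1:1, rt
Reagents that add atoms: water O
Why: The nitroxyl-catalysed oxidation with PhI(OAc)2 in aqueous acetonitrile takes a primary alcohol through the aldehyde hydrate to the acid under near-neutral conditions that leave an alkenyl iodide untouched.

Step 3
Reactants: 5 (E)-6-iodo-5-methylhex-5-enoic acid; 6 N,O-dimethylhydroxylamine hydrochloride
Product: 8 (E)-6-iodo-N-methoxy-N,5-dimethylhex-5-enamide, via acyl imidazole 7 (not isolated)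
Conditions: 1,1'-carbonyldiimidazole, CH2Cl2, 0 °C to rt; then MeNH(OMe)·HCl, rt
Reagents that add atoms: 1,1'-carbonyldiimidazole O=C(n1ccnc1)n1ccnc1; N,O-dimethylhydroxylamine hydrochloride CNOC.Cl
Why: Activation as the acyl imidazole followed by aminolysis is the standard Weinreb amide synthesis and contains nothing that can disturb the alkenyl iodide.

Step 4
Reactants: 8 (E)-6-iodo-N-methoxy-N,5-dimethylhex-5-enamide; 9 tributyl(1-ethoxyvinyl)stannane
Product: 11 (E)-N-methoxy-N,5-dimethyl-7-oxooct-5-enamide, via ethoxydiene 10 (not isolated)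
Conditions: Pd(PPh3)4 (5 mol %), toluene, 90 °C; then 1 M HCl, THF, 0 °C
Reagents that add atoms: tributyl(1-ethoxyvinyl)stannane CCCC[Sn](CCCC)(CCCC)C(=C)OCC; water O
Why: Stille coupling of an alkenyl iodide keeps the E geometry and brings in C8 and C7 as an enol ether, which brief cold aqueous acid hydrolyses to the methyl enone while the Weinreb amide stays intact.

Step 5
Reactants: 11 (E)-N-methoxy-N,5-dimethyl-7-oxooct-5-enamide
Product: 12 (E)-N-methoxy-N,5-dimethyl-7-(triisopropylsilyloxy)octa-5,7-dienamide
Conditions: i-Pr3SiOSO2CF3 (1.15 equiv), Et3N (2 equiv), CH2Cl2, −78 to 0 °C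
Reagents that add atoms: triisopropylsilyl triflate CC(C)[Si](OS(=O)(=O)C(F)(F)F)(C(C)C)C(C)C
Why: Soft enolisation (O-silylation by the silyl triflate, then deprotonation by Et3N at the unhindered alpha' methyl group) is the usual way from methyl enones to cross-conjugated 2-silyloxydienes; the less electrophilic amide is left alone, and the triisopropylsilyl group is chosen because it resists acid and silyl transfer in steps 6 and 7.

Step 6
Reactants: 12 (E)-N-methoxy-N,5-dimethyl-7-(triisopropylsilyloxy)octa-5,7-dienamide; 13 vinylmagnesium bromide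
Product: 15 (E)-7-methyl-9-(triisopropylsilyloxy)deca-1,7,9-trien-3-one, via magnesium chelate 14 (not isolated)
Conditions: CH2=CHMgBr (1.5 equiv), THF, −78 to 0 °C; inverse quench into cold aq. NaHSO4/Et2O; kept cold and used at once
Reagents that add atoms: vinylmagnesium bromide C=C[Mg]Br
Why: Weinreb ketone synthesis: the magnesium-chelated tetrahedral adduct holds until the quench so that only one vinyl group adds, and the cold acidic inverse quench protonates the released amine before it can add to the vinyl ketone; the trienone is handled cold and dilute to avoid uncatalysed cyclisation.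

Step 7
Reactants: 15 (E)-7-methyl-9-(triisopropylsilyloxy)deca-1,7,9-trien-3-one
Product: 16 (4aR,8aS)-4a-methyl-6-(triisopropylsilyloxy)-3,4,4a,7,8,8a-hexahydronaphthalen-1(2H)-one (cis-fused 10-methyl-8-silyloxyoctal-8-en-4-one; 5S,10R; H-5 and C14 both β)
Conditions: 3,3-diphenyl-1-(o-tolyl)tetrahydro-1H,3H-pyrrolo[1,2-c][1,3,2]oxazaborole (20 mol %, enantiomer as required for 16), HN(SO2CF3)2 (16 mol %), CH2Cl2, −78 °C; 15 added slowly (final 0.01 M), −78 to −40 °C; Et3N quench, chromatography
Reagents that add atoms: none
Why: The protonated oxazaborolidine binds the C4 carbonyl oxygen on the lone pair next to the vinyl group (B–O bond backed by a contact between C5–H and the ring oxygen), which lowers the enone LUMO and covers the Si face of C5, so that the silyloxydiene reaches the Re face in one strongly asynchronous [4+2] event in which C6–C7 is far advanced before C5–C10 forms and the developing positive charge is carried by the tertiary allylic C10 and the C8 oxygen. The closest known reactions are the additions of 2-(triisopropylsilyloxy)butadiene to enones and the cyclisations of trienals under the same catalyst, and the thermal or Lewis acid promoted type 1 intramolecular Diels–Alder reaction of 1,7,9-decatrien-3-ones. Ring B closes as the new cyclohexene through both σ bonds (six-centre pericyclic closure) and ring A closes at the same time as the fused six-membered ring spanned by the C1–C2–C3–C4 bridge. C5 is set by the catalyst-covered enone face, and C10 is tied to C5 by the E geometry of C9=C10 (C1 outside, C14 inside) and by the endo position of the bridging carbonyl under the diene, which together give the cis fusion with H-5 and C14 both β. Since C5 is erased in step 9, the selectivity that counts is the diene face at C10, which is the product of enone face and endo/exo mode: an exo adduct formed on the same enone face has the opposite C10, so the endo preference raised by the Lewis acid is needed and the trans-fused minor isomer is removed by chromatography before any contact with base. Regiochemistry is fixed by the bridge and agrees with the polarity (nucleophilic C7, electrophilic C6), while high dilution, low temperature, a slight deficit of HN(SO2CF3)2 and the robust silyl group hold back intermolecular Mukaiyama–Michael addition, the racemic background reaction and desilylation.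

Step 8
Reactants: 16 cis-fused adduct; 17 methylmagnesium bromide
Product: 18 4-hydroxy-4,10-dimethyl-8-(triisopropylsilyloxy)octal-8-ene (5β-H, 10β-Me; configuration at C4 open and of no consequence)
Conditions: CeCl3 (anhydrous, 2 equiv), MeMgBr (2 equiv), THF, −78 to 0 °C; aq. NH4Cl
Reagents that add atoms: methylmagnesium bromide C[Mg]Br
Why: Organocerium 1,2-addition (Imamoto conditions) delivers C15 to the hindered, enolisable C4 ketone without deprotonation and leaves the enol silane alone; the new C4 carbinol centre may form as either epimer because it is removed in step 9.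

Step 9
Reactants: 18 tertiary alcohol
Product: 19 (R)-5,8a-dimethyl-3,4,6,7,8,8a-hexahydronaphthalen-2(1H)-one (4,10-dimethyloctal-4-en-8-one, 10R)
Conditions: p-TsOH·H2O (0.2 equiv), benzene, 50 °C; purification on AgNO3-impregnated silica if needed
Reagents that add atoms: none
Why: Acid-catalysed E1 dehydration: ionisation of the tertiary C4 alcohol and reversible proton loss funnel the alkene isomers through the common C4 cation to the tetrasubstituted C4=C5 alkene (the outcome known for acid treatment of 4-hydroxyeudesmanes); the water released hydrolyses the enol silane to the C8 ketone, C5 ceases to be a stereocentre, C10 is untouched, and catalytic acid at mild temperature is chosen to stop before migration toward C6.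

Step 10
Reactants: 19 4,10-dimethyloctal-4-en-8-one; 20 allyl bromide
Product: 23 (3S,8aR)-3-allyl-5,8a-dimethyl-3,4,6,7,8,8a-hexahydronaphthalen-2(1H)-one (7β-allyl ketone), via lithium enolate 21 (not isolated), via 7α-allyl epimer 22 (not isolated)
Conditions: LiN(i-Pr)2 (1.05 equiv), THF, −78 °C; allyl bromide, DMPU, −78 to −20 °C; crude product with NaOMe (0.2 equiv), MeOH, rt
Reagents that add atoms: lithium diisopropylamide [Li]N(C(C)C)C(C)C; allyl bromide C=CCBr
Why: Kinetic enolate alkylation: the amide base removes a C7 proton rather than a neopentyl C9 proton, allyl bromide adds mainly along the axial (α) direction, and methoxide equilibration through the enolate then moves the allyl group into the equatorial 7β position, because the cyclohexene geometry of ring A fixes ring B as a chair with C14 axial.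

Step 11
Reactants: 23 7β-allyl ketone
Product: 24 7β-allyl-4,10-dimethyloctal-4-en-8β-ol
Conditions: LiBH(s-Bu)3 (1.2 equiv), THF, −78 °C; then NaOH, H2O2, 0 °C
Reagents that add atoms: none
Why: Reduction with the bulky trialkylborohydride follows the equatorial (α-face) trajectory, which is also the face away from axial C14, and should give the axial 8β alcohol cis to the 7β allyl group, as is general for 2-alkylcyclohexanones.

Step 12
Reactants: 24 8β-alcohol; 25 acetic anhydride
Product: 26 7β-allyl-4,10-dimethyloctal-4-en-8β-yl acetate
Conditions: Ac2O, pyridine, 4-(dimethylamino)pyridine (0.1 equiv), CH2Cl2, rt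
Reagents that add atoms: acetic anhydride CC(=O)OC(C)=O
Why: Nucleophile-catalysed acylation esterifies the single axial secondary alcohol, and fixing C8–O as the acetate before C12 reaches the acid level rules out closure to the 8,12-lactone.

Step 13
Reactants: 26 8β-acetate
Product: 28 8β-acetoxy-13-noreudesm-4-en-12-al, via vicinal diol 27 (not isolated)
Conditions: OsO4 (2 mol %), NaIO4 (4 equiv), 2,6-lutidine (2 equiv), dioxane/H2O 3:1, rt
Reagents that add atoms: osmium tetroxide O=[Os](=O)(=O)=O; sodium periodate [Na+].[O-]I(=O)(=O)=O; water O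
Why: Lemieux–Johnson cleavage: OsO4 dihydroxylates the unhindered monosubstituted alkene much faster than the tetrasubstituted C4=C5 alkene flanked by quaternary C10, and periodate cleaves the diol to the C12 aldehyde.

Step 14
Reactants: 28 C12 aldehyde; 29 dimethyl(methylidene)ammonium iodide
Product: 31 8β-acetoxyeudesma-4,11(13)-dien-12-al, via Mannich base 30 (not isolated)
Conditions: CH2=NMe2+ I− (3 equiv), Et3N (4 equiv), CH2Cl2, rt
Reagents that add atoms: dimethyl(methylidene)ammonium iodide C=[N+](C)C.[I-]
Why: Mannich reaction of the aldehyde with the iminium salt followed by elimination of dimethylamine is the standard alpha-methylenation of aldehydes and is mild enough for the acetate; C7 is not acidified and keeps its configuration.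

Step 15
Reactants: 31 enal
Product: 32 8β-acetoxyeudesma-4,11(13)-dien-12-oic acid
Conditions: NaClO2, NaH2PO4, 2-methylbut-2-ene (large excess), t-BuOH/H2O, 0 °C to rt
Reagents that add atoms: sodium chlorite [Na+].[O-]Cl=O
Why: Pinnick oxidation converts the 2-substituted acrolein into the acrylic acid without touching alkenes, the excess of 2-methylbut-2-ene intercepting hypochlorous acid before it can reach C4=C5.

Step 16
Reactants: 32 acrylic acid; 33 iodomethane
Product: 34 methyl 8β-acetoxyeudesma-4,11(13)-dien-12-oate
Conditions: MeI, K2CO3, DMF, rt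
Reagents that add atoms: iodomethane IC
Why: SN2 alkylation of the potassium carboxylate gives the methyl ester under conditions too weakly basic to cleave the acetate or to add to the acrylate.

Step 17
Reactants: 34 dienoate
Product: 35 methyl 8β-acetoxy-3-oxoeudesma-4,11(13)-dien-12-oate
Conditions: CrO3, 3,5-dimethylpyrazole (15 equiv each), CH2Cl2, −20 °C
Reagents that add atoms: chromium trioxide O=[Cr](=O)=O
Why: Allylic oxidation with the CrO3–3,5-dimethylpyrazole complex attacks only the electron-rich C4=C5 alkene and should choose C3, whose pseudoaxial α hydrogen is aligned and open, over C6, whose only aligned hydrogen (6β) is crowded by C14 and the 8β acetate and whose ketone would clash with C15, in line with the behaviour of eudesm-4-enes.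

Step 18
Reactants: 35 enone
Product: 36 methyl 8β-acetoxy-3β-hydroxyeudesma-4,11(13)-dien-12-oate
Conditions: NaBH4, CeCl3·7H2O, MeOH, −20 to 0 °C
Reagents that add atoms: none
Why: Luche reduction gives 1,2-reduction of the enone while the acrylate and the esters survive the short cold exposure, and hydride arrives axially from the α face, as with steroidal 4-en-3-ones, to give the pseudoequatorial 3β alcohol.

Step 19
Reactants: 36 3β-alcohol; 37 isobutyryl chloride
Product: 38 methyl 8β-acetoxy-3β-isobutyryloxyeudesma-4,11(13)-dien-12-oate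
Conditions: i-PrCOCl, pyridine, 4-(dimethylamino)pyridine (0.1 equiv), CH2Cl2, 0 °C to rt
Reagents that add atoms: isobutyryl chloride CC(C)C(=O)Cl
Why: Acylation of the only free hydroxyl group with an acid chloride and pyridine proceeds with retention at C3 because the C–O bond is not touched.

Step 20
Reactants: 38 3β-isobutyrate
Product: 39 methyl 8β-acetoxy-5α-hydroperoxy-3β-isobutyryloxyeudesma-4(15),11(13)-dien-12-oate (3S,5S,7R,8R,10R; target)
Conditions: O2, 5,10,15,20-tetraphenylporphyrin (1 mol %), visible light, CH2Cl2, −20 to 0 °C; no reductive work-up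
Reagents that add atoms: dioxygen O=O
Why: Schenck ene reaction: singlet oxygen attacks only the tetrasubstituted C4=C5 alkene (the acrylate is inert) from the α face opposite axial C14 and the β ester groups, bonds to C5 and takes a hydrogen from the freely rotating C15 methyl group to set 5α-OOH and the C4=C15 methylene, since on that face H-6α is equatorial and unaligned and H-3α is deactivated by the geminal acyloxy group.

Compound list
1 | hex-5-yn-1-ol | C#CCCCCO | starting material
2 | trimethylaluminium | C[Al](C)C | starting material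
3 | dimethyl[(E)-6-(dimethylalumanyloxy)-2-methylhex-1-enyl]alane | C[Al](C)OCCCC/C(C)=C/[Al](C)C | intermediate
4 | (E)-6-iodo-5-methylhex-5-en-1-ol | OCCCC/C(C)=C/I | intermediate
5 | (E)-6-iodo-5-methylhex-5-enoic acid | OC(=O)CCC/C(C)=C/I | intermediate
6 | N,O-dimethylhydroxylamine hydrochloride | CNOC.Cl | starting material
7 | (E)-1-(imidazol-1-yl)-6-iodo-5-methylhex-5-en-1-one | O=C(CCC/C(C)=C/I)n1ccnc1 | intermediate
8 | (E)-6-iodo-N-methoxy-N,5-dimethylhex-5-enamide | CON(C)C(=O)CCC/C(C)=C/I | intermediate
9 | tributyl(1-ethoxyvinyl)stannane | CCCC[Sn](CCCC)(CCCC)C(=C)OCC | starting material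
10 | (E)-7-ethoxy-N-methoxy-N,5-dimethylocta-5,7-dienamide | CON(C)C(=O)CCC/C(C)=C/C(=C)OCC | intermediate
11 | (E)-N-methoxy-N,5-dimethyl-7-oxooct-5-enamide | CON(C)C(=O)CCC/C(C)=C/C(C)=O | intermediate
12 | (E)-N-methoxy-N,5-dimethyl-7-(triisopropylsilyloxy)octa-5,7-dienamide | CON(C)C(=O)CCC/C(C)=C/C(=C)O[Si](C(C)C)(C(C)C)C(C)C | intermediate
13 | vinylmagnesium bromide | C=C[Mg]Br | starting material
14 | bromomagnesium alkoxide of the tetrahedral vinyl adduct of 12 | C=CC(O[Mg]Br)(N(C)OC)CCC/C(C)=C/C(=C)O[Si](C(C)C)(C(C)C)C(C)C | intermediate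
15 | (E)-7-methyl-9-(triisopropylsilyloxy)deca-1,7,9-trien-3-one | C=CC(=O)CCC/C(C)=C/C(=C)O[Si](C(C)C)(C(C)C)C(C)C | intermediate
16 | (4aR,8aS)-4a-methyl-6-(triisopropylsilyloxy)-3,4,4a,7,8,8a-hexahydronaphthalen-1(2H)-one | C1C[C@@H]2C(=O)CCC[C@]2(C)C=C1O[Si](C(C)C)(C(C)C)C(C)C | intermediate
17 | methylmagnesium bromide | C[Mg]Br | starting material
18 | 4-hydroxy-4,10-dimethyl-8-(triisopropylsilyloxy)octal-8-ene, 5β-H, 10β-Me, C4 open | C1C[C@@H]2C(C)(O)CCC[C@]2(C)C=C1O[Si](C(C)C)(C(C)C)C(C)C | intermediate
19 | (R)-5,8a-dimethyl-3,4,6,7,8,8a-hexahydronaphthalen-2(1H)-one | CC1=C2CCC(=O)C[C@@]2(C)CCC1 | intermediate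
20 | allyl bromide | C=CCBr | starting material
21 | lithium C7=C8 enolate of 19 | [Li]OC1=CCC2=C(C)CCC[C@]2(C)C1 | intermediate
22 | 7α-allyl-4,10-dimethyloctal-4-en-8-one | C=CC[C@@H]1CC2=C(C)CCC[C@]2(C)CC1=O | intermediate
23 | (3S,8aR)-3-allyl-5,8a-dimethyl-3,4,6,7,8,8a-hexahydronaphthalen-2(1H)-one (7β-allyl) | C=CC[C@H]1CC2=C(C)CCC[C@]2(C)CC1=O | intermediate
24 | 7β-allyl-4,10-dimethyloctal-4-en-8β-ol | C=CC[C@H]1CC2=C(C)CCC[C@]2(C)C[C@H]1O | intermediate
25 | acetic anhydride | CC(=O)OC(C)=O | starting material
26 | 7β-allyl-4,10-dimethyloctal-4-en-8β-yl acetate | C=CC[C@H]1CC2=C(C)CCC[C@]2(C)C[C@H]1OC(C)=O | intermediate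
27 | 7β-(2,3-dihydroxypropyl)-4,10-dimethyloctal-4-en-8β-yl acetate, carbinol centre open | OCC(O)C[C@H]1CC2=C(C)CCC[C@]2(C)C[C@H]1OC(C)=O | intermediate
28 | 8β-acetoxy-13-noreudesm-4-en-12-al | O=CC[C@H]1CC2=C(C)CCC[C@]2(C)C[C@H]1OC(C)=O | intermediate
29 | dimethyl(methylidene)ammonium iodide | C=[N+](C)C.[I-] | starting material
30 | 8β-acetoxy-13-(dimethylamino)eudesm-4-en-12-al, C11 open | CN(C)CC(C=O)[C@H]1CC2=C(C)CCC[C@]2(C)C[C@H]1OC(C)=O | intermediate
31 | 8β-acetoxyeudesma-4,11(13)-dien-12-al | C=C(C=O)[C@H]1CC2=C(C)CCC[C@]2(C)C[C@H]1OC(C)=O | intermediate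
32 | 8β-acetoxyeudesma-4,11(13)-dien-12-oic acid | C=C(C(=O)O)[C@H]1CC2=C(C)CCC[C@]2(C)C[C@H]1OC(C)=O | intermediate
33 | iodomethane | IC | starting material
34 | methyl 8β-acetoxyeudesma-4,11(13)-dien-12-oate | C=C(C(=O)OC)[C@H]1CC2=C(C)CCC[C@]2(C)C[C@H]1OC(C)=O | intermediate
35 | methyl 8β-acetoxy-3-oxoeudesma-4,11(13)-dien-12-oate | C=C(C(=O)OC)[C@H]1CC2=C(C)C(=O)CC[C@]2(C)C[C@H]1OC(C)=O | intermediate
36 | methyl 8β-acetoxy-3β-hydroxyeudesma-4,11(13)-dien-12-oate | C=C(C(=O)OC)[C@H]1CC2=C(C)[C@@H](O)CC[C@]2(C)C[C@H]1OC(C)=O | intermediate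
37 | isobutyryl chloride | CC(C)C(=O)Cl | starting material
38 | methyl 8β-acetoxy-3β-isobutyryloxyeudesma-4,11(13)-dien-12-oate | C=C(C(=O)OC)[C@H]1CC2=C(C)[C@@H](OC(=O)C(C)C)CC[C@]2(C)C[C@H]1OC(C)=O | intermediate
39 | methyl 8β-acetoxy-5α-hydroperoxy-3β-isobutyryloxyeudesma-4(15),11(13)-dien-12-oate | C=C(C(=O)OC)[C@H]1C[C@@]2(OO)C(=C)[C@@H](OC(=O)C(C)C)CC[C@]2(C)C[C@H]1OC(C)=O | target

Total step count: 20. Longest linear sequence: 20 steps (1 to 39).

Steps most likely to fail

Step 7.
- What may go wrong: Bond formation at the fully substituted C10 may be slow at the temperatures where the catalyst is selective. Proton or silyl transfer, intermolecular Mukaiyama–Michael addition and the uncatalysed racemic cycloaddition could then gain ground. Incomplete endo preference would also lower the enantiomeric purity at C10 once C5 is erased.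
- Fallback: It sets out from 15 and replaces catalytic induction by resolution. Me2AlCl in CH2Cl2 at −78 °C should give the racemic cis-fused adduct F1. The lithium salt of (S)-N,S-dimethyl-S-phenylsulfoximine (n-BuLi, THF, −78 °C) is then added to the C4 ketone. This should give one diastereomer per ketone enantiomer, separable by chromatography. The 10R β-hydroxysulfoximine F2 is heated in toluene, where retro-addition releases the ketone, and the route is rejoined at 16.

Step 20.
- What may go wrong: Hydrogen abstraction may occur from H-3α or from C6 instead of C15. Partial attack on the β face, a sluggish reaction of an alkene deactivated by the allylic ester, or acid-induced cleavage of the hydroperoxide during purification are also possible.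
- Fallback: It sets out from 36 and changes the order of events, so that the ene reaction is run on an ether and the ester is put on afterwards with the peroxide masked.
 - t-BuMe2SiCl and imidazole in DMF give the 3β-silyl ether F3. Its oxygen substituent withdraws less electron density from C4, and its bulk, geminal to C15, favours abstraction from the methyl group.
 - Photooxygenation as in step 20 should give the 5α-hydroperoxide F4.
 - 2-Methoxypropene with pyridinium p-toluenesulfonate masks it as the 2-methoxyprop-2-yl peroxyketal F5.
 - Bu4NF buffered with AcOH frees the 3β-alcohol F6.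
 - Isobutyryl chloride 37 with pyridine gives the isobutyrate peroxyketal F7.
 - AcOH/THF/H2O at rt removes the peroxyketal, and the route is rejoined at 39.

Step 6.
- What may go wrong: The liberated N,O-dimethylhydroxylamine may add in conjugate fashion during the quench. The enol silane may be hydrolysed in the acidic quench. The trienone may polymerise or cyclise prematurely on concentration.
- Fallback: It sets out from 12 and reaches the vinyl ketone by a neutral oxidation instead of an acyl substitution. i-Bu2AlH in THF at −78 °C with a potassium sodium tartrate work-up gives the dienal F8. Vinylmagnesium bromide 13 adds to give the allylic alcohol F9. Activated MnO2 in CH2Cl2 at 0 °C oxidises it with no amine and no acid present. The filtered solution of 15 is fed directly into step 7, where the route is rejoined.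

Further compounds
F1 | step 7 | racemic cis-fused 10-methyl-8-(triisopropylsilyloxy)octal-8-en-4-one (both enantiomers) | C1C[C@@H]2C(=O)CCC[C@]2(C)C=C1O[Si](C(C)C)(C(C)C)C(C)C.C1C[C@H]2C(=O)CCC[C@@]2(C)C=C1O[Si](C(C)C)(C(C)C)C(C)C
F2 | step 7 | 10R β-hydroxysulfoximine from 16 and (S)-N,S-dimethyl-S-phenylsulfoximine, C4 open | C1C[C@@H]2C(O)(C[S@@](=O)(=NC)c3ccccc3)CCC[C@]2(C)C=C1O[Si](C(C)C)(C(C)C)C(C)C
F3 | step 20 | methyl 8β-acetoxy-3β-(tert-butyldimethylsilyloxy)eudesma-4,11(13)-dien-12-oate | C=C(C(=O)OC)[C@H]1CC2=C(C)[C@@H](O[Si](C)(C)C(C)(C)C)CC[C@]2(C)C[C@H]1OC(C)=O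
F4 | step 20 | methyl 8β-acetoxy-3β-(tert-butyldimethylsilyloxy)-5α-hydroperoxyeudesma-4(15),11(13)-dien-12-oate | C=C(C(=O)OC)[C@H]1C[C@@]2(OO)C(=C)[C@@H](O[Si](C)(C)C(C)(C)C)CC[C@]2(C)C[C@H]1OC(C)=O
F5 | step 20 | 2-methoxyprop-2-yl peroxyketal of F4 | C=C(C(=O)OC)[C@H]1C[C@@]2(OOC(C)(C)OC)C(=C)[C@@H](O[Si](C)(C)C(C)(C)C)CC[C@]2(C)C[C@H]1OC(C)=O
F6 | step 20 | methyl 8β-acetoxy-3β-hydroxy-5α-(2-methoxyprop-2-ylperoxy)eudesma-4(15),11(13)-dien-12-oate | C=C(C(=O)OC)[C@H]1C[C@@]2(OOC(C)(C)OC)C(=C)[C@@H](O)CC[C@]2(C)C[C@H]1OC(C)=O
F7 | step 20 | methyl 8β-acetoxy-3β-isobutyryloxy-5α-(2-methoxyprop-2-ylperoxy)eudesma-4(15),11(13)-dien-12-oate | C=C(C(=O)OC)[C@H]1C[C@@]2(OOC(C)(C)OC)C(=C)[C@@H](OC(=O)C(C)C)CC[C@]2(C)C[C@H]1OC(C)=O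
F8 | step 6 | (E)-5-methyl-7-(triisopropylsilyloxy)octa-5,7-dienal | O=CCCC/C(C)=C/C(=C)O[Si](C(C)C)(C(C)C)C(C)C
F9 | step 6 | (E)-7-methyl-9-(triisopropylsilyloxy)deca-1,7,9-trien-3-ol (racemic carbinol) | C=CC(O)CCC/C(C)=C/C(=C)O[Si](C(C)C)(C(C)C)C(C)C
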